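**Plan**
- Retrosynthesis first cuts ring A of the chromone at C6–C7 and C7–C8. C7 and its oxygen go back to the carbonyl of dimethyl carbonate, C6 to the methyl of an acetyl group and C8 to a ring methyl group; these two groups sit on neighbouring carbons (future C4a and C8a) of a preformed 4-pyranone, and the acetyl carbonyl supplies C5 and its oxygen.
- The pyranone is then cut at O1–C8a and C4–C4a into hexadecanoylketene and pentane-2,4-dione, and the ketene goes back to hexadecanoyl chloride and Meldrum's acid.
- Forward: the C15 chain is joined to the two-carbon ketene unit first, the heterocyclic ring is built second, and ring A is closed last by a five-plus-one double Claisen condensation.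
- Stereochemistry: the target has no stereocentre and no stereogenic double bond, so nothing has to be controlled.

Key step: step 3

Remark on the chemistry: polycarbonyl compounds are drawn as one tautomer each (the acylated Meldrum's acid as its enol, the tetraketone in the keto form); which tautomer is present has no bearing on the route.

**Step 1**
Reactants: 1 hexadecanoyl chloride (palmitoyl chloride); 2 2,2-dimethyl-1,3-dioxane-4,6-dione (Meldrum's acid)
Product: 3 5-(1-hydroxyhexadecylidene)-2,2-dimethyl-1,3-dioxane-4,6-dione
Conditions: pyridine (2.2 equiv), CH2Cl2, 0 °C to rt; wash with cold 1 M HCl; used crude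
Reagents that add atoms: none
Why: Pyridine-mediated C-acylation of Meldrum's acid by an acid chloride (Oikawa–Yonemitsu acylation) is general for long-chain acyl chlorides, and the product should rest as its hydrogen-bonded enol, which resists a second acylation.

**Step 2**
Reactants: 3 5-(1-hydroxyhexadecylidene)-2,2-dimethyl-1,3-dioxane-4,6-dione; 4 pentane-2,4-dione (acetylacetone)
Product: 7 3-acetyl-2-methyl-6-pentadecyl-4H-pyran-4-one, via hexadecanoylketene 5 (not isolated), via 3-acetylhenicosane-2,4,6-trione 6 (not isolated)
Conditions: 4 (5 equiv), PhMe, 110 °C; evaporate; p-TsOH·H2O (10 mol %), PhMe, reflux, Dean–Stark trap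
Reagents that add atoms: none
Why: On heating, 3 should lose acetone and CO2 by retro-hetero-Diels–Alder fragmentation to acylketene 5, which acylates the central carbon of enolic 4 (ketene C-acylation, formally a hetero-Diels–Alder addition across the enol double bond) to give 6, and acid-catalysed cyclodehydration of its 1,3,5-tricarbonyl array can close only one six-membered oxygen ring, the 4-pyranone 7; O-acylation of the enol is reversible at this temperature and the excess of 4 holds back ketene dimerisation.

**Step 3**
Reactants: 7 3-acetyl-2-methyl-6-pentadecyl-4H-pyran-4-one; 8 dimethyl carbonate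
Product: 10 5,7-dihydroxy-2-pentadecyl-4H-chromen-4-one, via pyranyl keto ester 9 (not isolated)
Conditions: LiN(SiMe3)2 (4.5 equiv), THF, −78 °C; 8 (1.1 equiv), −78 to 50 °C; then 1 M HCl
Reagents that add atoms: none
Why: Proposed new method: excess LiN(SiMe3)2 should turn 7 into its acetyl enolate, which is C-methoxycarbonylated by 8 (Claisen condensation) to the β-keto ester 9 and so forms C6–C7; further base then removes a proton from the 2-methyl group, which is vinylogously activated by the ring carbonyl, and this lateral carbanion attacks the ester carbonyl in a Dieckmann-type 6-(enolendo)-exo-trig closure that forms C7–C8 and ring A. Loss of methoxide and enolisation of the resulting cyclohexenedione give the aromatic 5,7-diphenolate, which makes the sequence irreversible and is protonated to 10 on acidic work-up. The closest known reactions are the methoxycarbonylation of methyl ketone enolates with dialkyl carbonates, the conversion of 2-hydroxyacetophenones and diethyl carbonate into 4-hydroxycoumarins (the oxygen counterpart of this five-plus-one closure), Claisen cyclisations of polyketo ester polyanions to resorcinols, and lateral condensations of 2-methyl-4-pyranone carbanions. No stereocentre is formed. The step needs site selectivity among three acidic positions and a single carbonylation: the acetyl and methyl groups are held cis on the C2=C3 double bond of the pyranone, so the order of the two bond formations is immaterial (carbonylation at the 2-methyl group first would be closed by the acetyl enolate to the same ring); the carbanion at the first carbon of the pentadecyl chain is less acidic, forms reversibly and has no ester within reach; and adding only a slight excess of 8 to the preformed anion should keep a second carbonylation from competing with the intramolecular closure.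

**Compound list**
1 | hexadecanoyl chloride (palmitoyl chloride) | CCCCCCCCCCCCCCCC(=O)Cl | starting material
2 | 2,2-dimethyl-1,3-dioxane-4,6-dione (Meldrum's acid) | CC1(C)OC(=O)CC(=O)O1 | starting material
3 | 5-(1-hydroxyhexadecylidene)-2,2-dimethyl-1,3-dioxane-4,6-dione | CCCCCCCCCCCCCCCC(O)=C1C(=O)OC(C)(C)OC1=O | intermediate
4 | pentane-2,4-dione (acetylacetone) | CC(=O)CC(C)=O | starting material
5 | hexadecanoylketene (octadec-1-ene-1,3-dione) | CCCCCCCCCCCCCCCC(=O)C=C=O | intermediate (not isolated)
6 | 3-acetylhenicosane-2,4,6-trione | CCCCCCCCCCCCCCCC(=O)CC(=O)C(C(C)=O)C(C)=O | intermediate (not isolated)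
7 | 3-acetyl-2-methyl-6-pentadecyl-4H-pyran-4-one | CCCCCCCCCCCCCCCc1cc(=O)c(C(C)=O)c(C)o1 | intermediate
8 | dimethyl carbonate | COC(=O)OC | starting material
9 | methyl 3-(2-methyl-4-oxo-6-pentadecyl-4H-pyran-3-yl)-3-oxopropanoate (pyranyl keto ester) | CCCCCCCCCCCCCCCc1cc(=O)c(C(=O)CC(=O)OC)c(C)o1 | intermediate (not isolated)
10 | 5,7-dihydroxy-2-pentadecyl-4H-chromen-4-one | CCCCCCCCCCCCCCCc1cc(=O)c2c(O)cc(O)cc2o1 | target

Total step count: 3. Longest linear sequence: 3 steps (1 to 3 to 7 to 10).

**Steps most likely to fail**

Step 3 (key step). The second deprotonation may not compete, so that the sequence stalls after the first carbonylation. Carbonylation may also run on at the second methyl group or at the chain α-carbon, or methoxide may open the pyranone ring. The fallback uses known chemistry, sets out from hexadecanoyl chloride 1 and rejoins the route at target 10; ring A is bought and the heterocycle is closed last. Commercial 2,4,6-trihydroxyacetophenone would be acylated on all three oxygens with 1 (pyridine, CH2Cl2) to give 2-acetylbenzene-1,3,5-triyl trihexadecanoate F1. Baker–Venkataraman oxygen-to-carbon acyl migration with KOC(CH3)3 in THF should give 5-hydroxy-4-(3-oxooctadecanoyl)-1,3-phenylene dihexadecanoate F2. Heating F2 with HCl in MeOH should close the pyranone ring by cyclodehydration and remove the two remaining palmitates by transesterification, giving 10.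

Step 2. The acylketene may dimerise or be taken up at the enol oxygen instead of at carbon, and the triacylmethane may lose an acetyl group by retro-Claisen cleavage during the acid treatment. The fallback avoids the ketene, sets out from pentane-2,4-dione 4 and hexadecanoyl chloride 1, and rejoins the route at tetraketone 6. Compound 4 would be C-acetylated (MgCl2, pyridine, acetyl chloride, CH2Cl2) to 3-acetylpentane-2,4-dione F3, and 1 would be converted with methanol and pyridine into methyl hexadecanoate F4. F3 would be taken with LiN(iPr)2 (3.3 equiv, THF, −78 to 0 °C) to its dianion, deprotonated at the central carbon and at one terminal methyl group. Claisen acylation of the terminal carbanion by F4 (Hauser–Harris dianion acylation) should give 6, which is cyclised with p-TsOH as in step 2.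

Step 1. Acylation may occur at oxygen or twice, and the acylated Meldrum's acid may be lost by hydrolysis or premature ketene formation during isolation. The fallback sets out from hexadecanoyl chloride 1 and rejoins the route at acylketene 5. The lithium enolate of tert-butyl acetate (LiN(iPr)2, 2 equiv, THF, −78 °C) would be acylated by 1 in a crossed Claisen condensation to tert-butyl 3-oxooctadecanoate F5. Acetone, (CF3CO)2O and CF3CO2H should convert F5 into 2,2-dimethyl-6-pentadecyl-4H-1,3-dioxin-4-one F6, a ketene precursor that can be purified and stored. Heating F6 with 4 in xylene at 130 °C should release acetone and give 5, which continues as in step 2.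

**Further compounds**
F1 | step 3 | 2-acetylbenzene-1,3,5-triyl trihexadecanoate | CC(=O)c1c(OC(=O)CCCCCCCCCCCCCCC)cc(OC(=O)CCCCCCCCCCCCCCC)cc1OC(=O)CCCCCCCCCCCCCCC
F2 | step 3 | 5-hydroxy-4-(3-oxooctadecanoyl)-1,3-phenylene dihexadecanoate | CCCCCCCCCCCCCCCC(=O)CC(=O)c1c(O)cc(OC(=O)CCCCCCCCCCCCCCC)cc1OC(=O)CCCCCCCCCCCCCCC
F3 | step 2 | 3-acetylpentane-2,4-dione | CC(=O)C(C(C)=O)C(C)=O
F4 | step 2 | methyl hexadecanoate | CCCCCCCCCCCCCCCC(=O)OC
F5 | step 1 | tert-butyl 3-oxooctadecanoate | CCCCCCCCCCCCCCCC(=O)CC(=O)OC(C)(C)C
F6 | step 1 | 2,2-dimethyl-6-pentadecyl-4H-1,3-dioxin-4-one | CCCCCCCCCCCCCCCC1=CC(=O)OC(C)(C)O1
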